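Numbering: C1 = O-bearing ring-fusion carbon, C2/C3 = cyclopentane CH2, C4 = quaternary C–CH3, C5 = fusion CH, C6/C7 = cyclopropane CH, C8/C9 = cycloheptane CH2, C10 = CH–CH3, C11 = CMe2, C7' = benzylic CH, C1'–C6' = arene.
Cuts, in retrosynthetic order: both aryl–CHO bonds and C7'–CH2(isobutyl); aryl–C7' and aryl–O, leaving a C1–O–C7'(=O)–C4 bridged lactone plus 1,3,5-trifluorobenzene; C6–C7 and C7–C11 together; then C6=C11, C1–O, C9–C10, C1–C10, C5–C6 and C4–CH3, back to a cyclopentenone acid.
Enabling feature: C6–C7 belongs to both the cyclopropane and the cycloheptane, C11 is the CMe2 end of a former isobutenyl group on C5, C8 next to C7 can be a carbonyl group, and C1, in the 1,5-position of the chain, has no hydrogen. One carbene centre at C7 can therefore close both rings.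
Forward ring order: cyclopentane (bought) → lactone bridge (iodolactonisation) → cycloheptane + cyclopropane (one carbene addition) → benzoxepine (aryllithium opening of the lactone, then SNAr).
Stereochemistry: C4 from a catalytic enantioselective methyl conjugate addition; C5 by cuprate attack anti to the ester; C10 by Claisen chirality transfer from a CBS-set carbinol at C2; C1 by tethered carboxylate delivery; C6/C7 by allylic strain plus the tether; C7' by exo attack on a benzylic cation.

Key step: step 13

Remark: the sense of induction in steps 2 and 6 follows the catalyst enantiomer; the ligand enantiomer that gives (R)-3 is assumed in step 2, and acid 1 is taken as a catalogue compound.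

Step 1
Reactants: 1 3-oxocyclopent-1-ene-1-carboxylic acid
Product: 2 tert-butyl 3-oxocyclopent-1-ene-1-carboxylate
Conditions: Cl3CC(=NH)Ot-Bu, CH2Cl2–cyclohexane, 23 °C
Reagents that add atoms: tert-butyl 2,2,2-trichloroacetimidate, CC(C)(C)OC(=N)C(Cl)(Cl)Cl
Why: O-alkylation of a carboxylic acid by a trichloroacetimidate is mild enough for the enone, and the bulky ester later serves as a steric shield and as the one ester that can be removed without base.

Step 2
Reactants: 2 tert-butyl 3-oxocyclopent-1-ene-1-carboxylate
Product: 3 tert-butyl (1R)-1-methyl-3-oxocyclopentane-1-carboxylate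
Conditions: Me2Zn, (CuOTf)2·C6H6 (2.5 mol %), chiral bidentate aryloxide-NHC–Ag(I) complex (2.5 mol %), t-BuOMe, −30 °C; aq NH4Cl
Reagents that add atoms: dimethylzinc, C[Zn]C
Why: Copper-catalysed enantioselective conjugate addition of a dialkylzinc to a cyclic γ-keto-α,β-unsaturated ester is an established route to all-carbon quaternary centres, and the chiral NHC–Cu complex selects the enone face so that C4 forms with R configuration.

Step 3
Reactants: 3 tert-butyl (1R)-1-methyl-3-oxocyclopentane-1-carboxylate
Product: 5 tert-butyl (1S)-1-methyl-4-oxocyclopent-2-ene-1-carboxylate, via trimethylsilyl enol ether 4 (not isolated)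
Conditions: LDA, TMSCl, THF, −78 °C; then Pd(OAc)2, MeCN, 23 °C
Reagents that add atoms: chlorotrimethylsilane, C[Si](C)(C)Cl (its silyl group is found in 4 only)
Why: Saegusa–Ito dehydrogenation, in which kinetic deprotonation takes the unhindered C1 methylene and only the C1=C5 enone can form because C4 has no hydrogen; C4 is untouched and its descriptor changes only through CIP priorities.

Step 4
Reactants: 5 tert-butyl (1S)-1-methyl-4-oxocyclopent-2-ene-1-carboxylate; 6 vinylmagnesium bromide; 7 acetaldehyde
Product: 9 tert-butyl (1S,2S)-3-(1-hydroxyethyl)-1-methyl-4-oxo-2-vinylcyclopentane-1-carboxylate (vinyl cis to the C4 methyl; mixture at C1 and the carbinol carbon), via bromomagnesium enolate 8 (not isolated)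
Conditions: 6, CuBr·SMe2 (20 mol %), THF, −78 °C; then 7, −78 °C; aq NH4Cl
Reagents that add atoms: none
Why: Copper-catalysed 1,4-addition followed by aldol capture of the enolate (three-component coupling of the prostanoid type); vinyl should enter C5 anti to the tert-butoxycarbonyl group, which is both the bulkier C4 substituent and the better σ-acceptor, so it ends cis to the methyl group, and the two aldol centres are erased in step 5.

Step 5
Reactants: 9 aldol adduct
Product: 11 tert-butyl (1S,2S,3E)-3-ethylidene-1-methyl-4-oxo-2-vinylcyclopentane-1-carboxylate, via secondary mesylate 10 (not isolated)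
Conditions: MsCl, Et3N, CH2Cl2, 0 °C; then DBU, 0 → 23 °C
Reagents that add atoms: methanesulfonyl chloride, CS(=O)(=O)Cl (its atoms are found in 10 only)
Why: Mesylation and E1cB elimination should give the conjugated exocyclic enone as the more stable E isomer (methyl turned away from the carbonyl group), as is usual for 2-alkylidenecyclopentanones.

Step 6
Reactants: 11 E-ethylidene enone
Product: 12 tert-butyl (1S,2S,3E,4S)-3-ethylidene-4-hydroxy-1-methyl-2-vinylcyclopentane-1-carboxylate (C2–OH on the face of the vinyl and methyl groups, trans to the ester)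
Conditions: (R)-Me-CBS (20 mol %), catecholborane, toluene, −78 °C; aq NaOH
Reagents that add atoms: none
Why: Corey–Bakshi–Shibata 1,2-reduction under catalyst control, with the alkylidene carbon C1 as the large and C3H2 as the small substituent, so the (R)-oxazaborolidine delivers hydride to the ester face and sets (S)-C2, while catecholborane leaves the vinyl group and the ester alone.

Step 7
Reactants: 12 allylic alcohol; 13 2-methoxypropene
Product: 16 tert-butyl (1S,2S)-1-methyl-3-[(2S)-4-oxopentan-2-yl]-2-vinylcyclopent-3-ene-1-carboxylate, via mixed acetone ketal 14 (not isolated), via allyl isopropenyl ether 15 (not isolated)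
Conditions: 13 (excess), PPTS (5 mol %), toluene, 23 °C, then sealed tube, 120 °C
Reagents that add atoms: none
Why: Ketal exchange, loss of methanol and Claisen rearrangement of the isopropenyl ether (Marbet–Saucy variant); the suprafacial [3,3] shift forms C9–C10 on the alkene face that carried the C2–O bond, so the E geometry and (S)-C2 translate into (S)-C10, the alkene moves to C1=C2, and the chain arrives as the methyl ketone C8(=O)–C7H3.

Step 8
Reactants: 16 cyclopentene tert-butyl ester
Product: 17 (1S,2S)-1-methyl-3-[(2S)-4-oxopentan-2-yl]-2-vinylcyclopent-3-ene-1-carboxylic acid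
Conditions: TMSOTf, 2,6-lutidine, CH2Cl2, 0 °C; aq citric acid
Reagents that add atoms: none
Why: Silyl-triflate-mediated cleavage of the tert-butyl ester (loss of isobutene) avoids protic acid that could protonate the trisubstituted alkene and scramble C10, and the silyl ester and any silyl enol ether are hydrolysed in the work-up.

Step 9
Reactants: 17 cyclopentene acid
Product: 18 (1S,4S,6S,7R)-6-iodo-4-methyl-1-[(2S)-4-oxopentan-2-yl]-7-vinyl-2-oxabicyclo[2.2.1]heptan-3-one
Conditions: I2, KI, NaHCO3, MeCN–H2O, 0 → 23 °C, dark
Reagents that add atoms: iodine, II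
Why: Iodolactonisation, in which the carboxylate attacks the tertiary (Markovnikov) terminus C1 of the iodonium ion of the electron-rich ring alkene in an anti addition, and the tether allows only C1–O cis to C7'; the vinyl group is far less nucleophilic and its lactonisation would need a trans-fused bicyclo[3.3.0] ring.

Step 10
Reactants: 18 iodolactone
Product: 19 (1S,4S,7R)-4-methyl-1-[(2S)-4-oxopentan-2-yl]-7-vinyl-2-oxabicyclo[2.2.1]heptan-3-one
Conditions: Bu3SnH, AIBN (cat.), benzene, 80 °C
Reagents that add atoms: none
Why: Radical-chain hydrodeiodination is the standard follow-up to iodolactonisation; the secondary C2 radical has no alkene in 5-exo or 6-exo reach and is simply reduced, so C2 becomes CH2 and no other centre is affected.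

Step 11
Reactants: 19 vinyl lactone; 20 2-methylbut-2-ene
Product: 21 (1S,4S,7R)-4-methyl-7-(2-methylprop-1-en-1-yl)-1-[(2S)-4-oxopentan-2-yl]-2-oxabicyclo[2.2.1]heptan-3-one
Conditions: 20 (large excess), Hoveyda–Grubbs II (5–10 mol %), CH2Cl2, 40 °C, sealed tube
Reagents that add atoms: none
Why: Olefin cross-metathesis of a terminal alkene with 2-methylbut-2-ene is the standard way to turn vinyl into 2-methylprop-1-enyl, and postponing it until after step 9 keeps a second electron-rich alkene out of the halolactonisation.

Step 12
Reactants: 21 isobutenyl methyl ketone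
Product: 23 (1S,4S,7R)-1-[(2S)-5-diazo-4-oxopentan-2-yl]-4-methyl-7-(2-methylprop-1-en-1-yl)-2-oxabicyclo[2.2.1]heptan-3-one, via trifluoroacetyl diketone 22 (not isolated)
Conditions: LiHMDS, THF, −78 °C; CF3CO2CH2CF3; then MsN3, Et3N, H2O, MeCN, 23 °C
Reagents that add atoms: 2,2,2-trifluoroethyl trifluoroacetate, O=C(OCC(F)(F)F)C(F)(F)F (its acyl group is found in 22 only); methanesulfonyl azide, CS(=O)(=O)N=[N+]=[N-]
Why: Detrifluoroacetylative diazo transfer, in which the kinetic enolate forms at the methyl group C7 (C9 is next to the branched C10 and the lactone has no α-hydrogen) and the activated 1,3-diketone takes up N2 from the sulfonyl azide with loss of the trifluoroacetyl group.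

Step 13
Reactants: 23 diazoketone lactone
Product: 24 tetracyclic keto lactone (8-oxoaromadendrane skeleton with the C1–O–C7'(=O)–C4 lactone bridge; 1S,4S,5R,6S,7R,10S; H5 syn to the lactone, H6 and H7 cis to each other and anti to H5)
Conditions: Rh2(cap)4 (1 mol %), CH2Cl2, reflux, syringe-pump addition of 23 at high dilution
Reagents that add atoms: none
Why: Loss of N2 from 23 at rhodium gives an electrophilic metal carbene at C7 that transfers to the nucleophilic trisubstituted C6=C11 bond in a single, asynchronous [2+1] event; the nearest established reaction type is the intramolecular cyclopropanation of terminal α-diazoketones, for which bicyclo[5.1.0]octan-2-ones mark the large-ring end of the known range. The cycloheptanone (C1–C5–C6–C7–C8–C9–C10) closes in a 7-exo sense through C6–C7, with C11 left outside that ring, and the cyclopropane (C6–C7–C11) closes in the same carbene transfer through C6–C7 and C7–C11. C6 is set by A(1,3) strain: the C11 methyl group cis to C5 pushes H5 into the plane of the alkene, C1 and C4 then flank opposite π faces, and a carbene anchored on C1 by the chain C10–C9–C8 can only meet the C1-side face, which leaves H6 anti to H5. C7 is set by the tether, because a chain of this length can bridge the new three-membered ring only in a cis fusion (H7 syn to H6). Chemoselectivity for the alkene over C–H insertion and carbene dimerisation is required: the position that would give a cyclopentanone is the hydrogen-free C1 or a primary methyl group, carboxamidate ligands on rhodium favour cyclopropanation over insertion, and slow addition keeps the diazo concentration low. The rigid 2-oxabicyclo[2.2.1]heptanone holds the C10–C1–C5–C6 dihedral angle near 60°, so both arms are pre-oriented and the entropic cost of seven-ring formation is reduced.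

Step 14
Reactants: 24 keto lactone
Product: 25 C8 enol triflate (C8=C9) of 24, all stereocentres unchanged
Conditions: KHMDS, THF, −78 °C; PhNTf2
Reagents that add atoms: N-phenylbis(trifluoromethanesulfonimide), O=S(=O)(N(c1ccccc1)S(=O)(=O)C(F)(F)F)C(F)(F)F
Why: Kinetic enolisation and O-triflation can occur only toward C9, because an enolate toward the cyclopropane carbon C7 would be a strained alkylidenecyclopropane and the lactone has no α-hydrogen.

Step 15
Reactants: 25 enol triflate
Product: 26 Δ8 alkene lactone (C8=C9 next to the cyclopropane)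
Conditions: Pd(OAc)2 (5 mol %), PPh3 (10 mol %), HCO2H, Et3N, DMF, 60 °C
Reagents that add atoms: none
Why: Palladium-catalysed formate reduction of an enol triflate replaces C8–O by C8–H without a radical or cation at the cyclopropylcarbinyl position, which diazene- or xanthate-based deoxygenations would risk.

Step 16
Reactants: 26 alkene lactone
Product: 27 saturated aromadendrane lactone (1S,4S,5R,6R,7R,10S)
Conditions: TsNHNH2, NaOAc, DME–H2O, reflux
Reagents that add atoms: none
Why: Diimide reduction transfers H2 in a concerted syn fashion to the cis-disubstituted alkene and cannot hydrogenolyse the adjacent cyclopropane.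

Step 17
Reactants: 27 saturated lactone; 28 1,3,5-trifluorobenzene
Product: 31 4',6'-difluorobenzoxepinone (aryl ketone at C7', aryl C2'–O–C1 ether, terpene centres unchanged), via 2,4,6-trifluorophenyllithium 29 (not isolated), via lithium keto alkoxide 30 (not isolated)
Conditions: 28, n-BuLi, THF, −78 °C; 27, −78 → −40 °C; then DMPU, 23 → 60 °C
Reagents that add atoms: none
Why: Fluorine-directed lithiation, acyl substitution at the strained lactone (the ketone formed is too hindered for a second addition) and intramolecular SNAr of the released C1 alkoxide on the ortho C–F bond activated by the ketone close the seven-membered oxepine, and the C1–O bond is never broken, so no stereocentre is at risk.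

Step 18
Reactants: 31 difluorobenzoxepinone
Product: 32 4',6'-bis(benzyloxy)benzoxepinone
Conditions: BnOH, NaH, DMF, 0 → 100 °C
Reagents that add atoms: benzyl alcohol, OCc1ccccc1
Why: Twofold SNAr of fluoride ortho and para to the non-enolisable aryl ketone by benzyloxide installs both phenol oxygens in a form that falls off during the later hydrogenation.

Step 19
Reactants: 32 bis(benzyloxy) ketone
Product: 33 C7' benzylic alcohol (either epimer, the centre is ionised next)
Conditions: LiAlH4, THF, 0 → 40 °C
Reagents that add atoms: none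
Why: Hydride reduction of the hindered diaryl-type ketone needs a small, strong donor, and the configuration of the new carbinol is irrelevant.

Step 20
Reactants: 33 benzylic alcohol; 34 trimethyl(2-methylallyl)silane
Product: 35 (7'R)-7'-(2-methylallyl) bis(benzyl ether)
Conditions: 34, BF3·OEt2 (20 mol %), CH2Cl2, −78 → −30 °C
Reagents that add atoms: none
Why: Lewis-acid ionisation of the 2,4,6-trialkoxybenzylic alcohol and Hosomi–Sakurai-type capture; the cation cannot eliminate because C4 is quaternary, and it should be attacked from the exo face (the side of the one-atom bridge C5, which offers only H5) rather than from the C2–C3 side, where a C3 hydrogen lies next to C7', and this places the chain as in the target.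

Step 21
Reactants: 35 methallyl bis(benzyl ether)
Product: 36 (7'R)-7'-isobutyl-4',6'-diphenol
Conditions: H2 (1 atm), 10 % Pd/C, EtOAc–EtOH, 23 °C
Reagents that add atoms: none
Why: Heterogeneous hydrogenation saturates the 1,1-disubstituted alkene and hydrogenolyses both benzyl ethers in one operation, while the unconjugated dimethylcyclopropane and the tertiary alkyl aryl ether are inert at 1 atm.

Step 22
Reactants: 36 diphenol
Product: 37 target CNP0189833.2 (1S,4R,5R,6R,7R,10S,7'R)
Conditions: POCl3, DMF, EtOAc, 0 → 23 °C; then H2O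
Reagents that add atoms: N,N-dimethylformamide, CN(C)C=O; water, O
Why: Vilsmeier–Haack formylation of a phloroglucinol-type ring; the only two free positions C3' and C5' are each flanked by two oxygen donors, the free phenols keep the ring nucleophilic after the first iminium is in place, and the mild conditions spare the tertiary aryl ether and the cyclopropane.

Compound list
1 | 3-oxocyclopent-1-ene-1-carboxylic acid | O=C1CCC(C(=O)O)=C1 | starting material
2 | tert-butyl 3-oxocyclopent-1-ene-1-carboxylate | O=C1CCC(C(=O)OC(C)(C)C)=C1 | intermediate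
3 | tert-butyl (1R)-1-methyl-3-oxocyclopentane-1-carboxylate | O=C1C[C@](C)(C(=O)OC(C)(C)C)CC1 | intermediate
4 | tert-butyl (1R)-1-methyl-3-(trimethylsilyloxy)cyclopent-3-ene-1-carboxylate | C[Si](C)(C)OC1=CC[C@@](C)(C(=O)OC(C)(C)C)C1 | intermediate
5 | tert-butyl (1S)-1-methyl-4-oxocyclopent-2-ene-1-carboxylate | O=C1C[C@](C)(C(=O)OC(C)(C)C)C=C1 | intermediate
6 | vinylmagnesium bromide | C=C[Mg]Br | starting material
7 | acetaldehyde | CC=O | starting material
8 | bromomagnesium enolate (C1=C2–OMgBr) of the vinyl adduct, vinyl cis to the C4 methyl | Br[Mg]OC1=C[C@H](C=C)[C@@](C)(C(=O)OC(C)(C)C)C1 | intermediate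
9 | tert-butyl (1S,2S)-3-(1-hydroxyethyl)-1-methyl-4-oxo-2-vinylcyclopentane-1-carboxylate | O=C1C[C@](C)(C(=O)OC(C)(C)C)[C@@H](C=C)C1C(C)O | intermediate
10 | mesylate of 9 | O=C1C[C@](C)(C(=O)OC(C)(C)C)[C@@H](C=C)C1C(C)OS(C)(=O)=O | intermediate
11 | tert-butyl (1S,2S,3E)-3-ethylidene-1-methyl-4-oxo-2-vinylcyclopentane-1-carboxylate | C/C=C1/C(=O)C[C@](C)(C(=O)OC(C)(C)C)[C@H]1C=C | intermediate
12 | tert-butyl (1S,2S,3E,4S)-3-ethylidene-4-hydroxy-1-methyl-2-vinylcyclopentane-1-carboxylate | C/C=C1/[C@@H](O)C[C@](C)(C(=O)OC(C)(C)C)[C@H]1C=C | intermediate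
13 | 2-methoxypropene | C=C(C)OC | starting material
14 | 2-methoxyprop-2-yl ether (mixed acetone ketal) of 12 | C/C=C1/[C@@H](OC(C)(C)OC)C[C@](C)(C(=O)OC(C)(C)C)[C@H]1C=C | intermediate
15 | isopropenyl ether of 12 | C/C=C1/[C@@H](OC(C)=C)C[C@](C)(C(=O)OC(C)(C)C)[C@H]1C=C | intermediate
16 | tert-butyl (1S,2S)-1-methyl-3-[(2S)-4-oxopentan-2-yl]-2-vinylcyclopent-3-ene-1-carboxylate | CC(=O)C[C@H](C)C1=CC[C@](C)(C(=O)OC(C)(C)C)[C@H]1C=C | intermediate
17 | (1S,2S)-1-methyl-3-[(2S)-4-oxopentan-2-yl]-2-vinylcyclopent-3-ene-1-carboxylic acid | CC(=O)C[C@H](C)C1=CC[C@](C)(C(=O)O)[C@H]1C=C | intermediate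
18 | (1S,4S,6S,7R)-6-iodo-4-methyl-1-[(2S)-4-oxopentan-2-yl]-7-vinyl-2-oxabicyclo[2.2.1]heptan-3-one | O=C1O[C@@]2([C@@H](I)C[C@@]1(C)[C@H]2C=C)[C@@H](C)CC(C)=O | intermediate
19 | (1S,4S,7R)-4-methyl-1-[(2S)-4-oxopentan-2-yl]-7-vinyl-2-oxabicyclo[2.2.1]heptan-3-one | O=C1O[C@@]2(CC[C@@]1(C)[C@H]2C=C)[C@@H](C)CC(C)=O | intermediate
20 | 2-methylbut-2-ene | CC=C(C)C | starting material
21 | (1S,4S,7R)-4-methyl-7-(2-methylprop-1-en-1-yl)-1-[(2S)-4-oxopentan-2-yl]-2-oxabicyclo[2.2.1]heptan-3-one | O=C1O[C@@]2(CC[C@@]1(C)[C@H]2C=C(C)C)[C@@H](C)CC(C)=O | intermediate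
22 | C7-trifluoroacetyl derivative of 21 (1,3-diketone) | O=C1O[C@@]2(CC[C@@]1(C)[C@H]2C=C(C)C)[C@@H](C)CC(=O)CC(=O)C(F)(F)F | intermediate
23 | (1S,4S,7R)-1-[(2S)-5-diazo-4-oxopentan-2-yl]-4-methyl-7-(2-methylprop-1-en-1-yl)-2-oxabicyclo[2.2.1]heptan-3-one | O=C1O[C@@]2(CC[C@@]1(C)[C@H]2C=C(C)C)[C@@H](C)CC(=O)C=[N+]=[N-] | intermediate
24 | 8-oxoaromadendrane 1,7'-lactone (1S,4S,5R,6S,7R,10S) | O=C1O[C@]23CC[C@@]1(C)[C@H]2[C@H]1[C@@H](C(=O)C[C@@H]3C)C1(C)C | intermediate
25 | C8 enol triflate of 24 | O=C1O[C@]23CC[C@@]1(C)[C@H]2[C@H]1[C@@H](C(OS(=O)(=O)C(F)(F)F)=C[C@@H]3C)C1(C)C | intermediate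
26 | Δ8 aromadendrene 1,7'-lactone | O=C1O[C@]23CC[C@@]1(C)[C@H]2[C@H]1[C@@H](C=C[C@@H]3C)C1(C)C | intermediate
27 | aromadendrane 1,7'-lactone (1S,4S,5R,6R,7R,10S) | O=C1O[C@]23CC[C@@]1(C)[C@H]2[C@H]1[C@@H](CC[C@@H]3C)C1(C)C | intermediate
28 | 1,3,5-trifluorobenzene | Fc1cc(F)cc(F)c1 | starting material
29 | 2,4,6-trifluorophenyllithium | [Li]c1c(F)cc(F)cc1F | intermediate
30 | lithium C1 alkoxide of the ring-opened 2,4,6-trifluorophenyl ketone | [Li+].[O-][C@]12CC[C@](C)(C(=O)c3c(F)cc(F)cc3F)[C@H]1[C@H]1[C@@H](CC[C@@H]2C)C1(C)C | intermediate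
31 | 4',6'-difluorobenzoxepinone | O=C1c2c(F)cc(F)cc2O[C@]23CC[C@@]1(C)[C@H]2[C@H]1[C@@H](CC[C@@H]3C)C1(C)C | intermediate
32 | 4',6'-bis(benzyloxy)benzoxepinone | O=C1c2c(OCc4ccccc4)cc(OCc4ccccc4)cc2O[C@]23CC[C@@]1(C)[C@H]2[C@H]1[C@@H](CC[C@@H]3C)C1(C)C | intermediate
33 | C7' benzylic alcohol | OC1c2c(OCc4ccccc4)cc(OCc4ccccc4)cc2O[C@]23CC[C@@]1(C)[C@H]2[C@H]1[C@@H](CC[C@@H]3C)C1(C)C | intermediate
34 | trimethyl(2-methylallyl)silane | C=C(C)C[Si](C)(C)C | starting material
35 | (7'R)-7'-(2-methylallyl) bis(benzyl ether) | C=C(C)C[C@H]1c2c(OCc4ccccc4)cc(OCc4ccccc4)cc2O[C@]23CC[C@@]1(C)[C@H]2[C@H]1[C@@H](CC[C@@H]3C)C1(C)C | intermediate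
36 | (7'R)-7'-isobutyl-4',6'-diphenol | CC(C)C[C@H]1c2c(O)cc(O)cc2O[C@]23CC[C@@]1(C)[C@H]2[C@H]1[C@@H](CC[C@@H]3C)C1(C)C | intermediate
37 | CNP0189833.2 | CC(C)C[C@H]1c2c(O)c(C=O)c(O)c(C=O)c2O[C@]23CC[C@@]1(C)[C@H]2[C@H]1[C@@H](CC[C@@H]3C)C1(C)C | target

Total step count: 22. Longest linear sequence: 22 steps (1 → 37).

Steps most likely to fail

1. Step 13. Closure of the seven-membered ring may lose the race against bimolecular carbene coupling, insertion into the allylic C5–H or the C2–H bond, or Wolff rearrangement. The fallback sets out from 19 and returns at 24, and it builds the two rings one after the other.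
- The kinetic lithium enolate of 19 is aminomethylated at C7 with dimethylmethyleneiminium iodide to the Mannich base F1.
- Methyl iodide gives the methiodide F2, and mild base eliminates the amine to the vinyl ketone F3.
- Ring-closing metathesis (Hoveyda–Grubbs II) joins C6 and C7 in the cycloheptenone F4.
- Sulfur-ylide cyclopropanation of this enone with diphenylsulfonium isopropylide should add C11 to C6 on the face anti to the C5–C4 bond and close onto C7, giving 24.

2. Step 17. The aryllithium loses LiF above about −50 °C, whereas attack on a carbonyl group next to the quaternary C4 may need more thermal energy, so incomplete addition and aryne-derived decomposition can compete. The fallback sets out from 27 and returns at 31, and it moves the arylation to the aldehyde oxidation level.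
- DIBAL-H reduces 27 to the lactol F5.
- Excess 29 adds to the open hydroxy-aldehyde form of F5 to give the diol F6.
- Dess–Martin oxidation of the secondary benzylic alcohol gives the hydroxy ketone F7.
- KHMDS in THF then triggers the intramolecular SNAr to 31.

3. Step 11. Steric shielding of the vinyl group between two fully substituted bridgeheads may stop metallacyclobutane formation, so the catalyst decays before turnover. The fallback sets out from 19 and returns at 21, and it replaces metathesis by cleavage and olefination.
- Ozonolysis (Me2S work-up) gives the keto aldehyde F8.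
- The non-basic, aldehyde-selective Takai–Utimoto olefination with 2,2-diiodopropane and CrCl2 then gives 21 without touching the methyl ketone and without risking β-elimination of the lactone oxygen.

Further compounds
F1 | step 13 | C7-(dimethylaminomethyl) ketone (Mannich base of 19) | O=C1O[C@@]2(CC[C@@]1(C)[C@H]2C=C)[C@@H](C)CC(=O)CCN(C)C
F2 | step 13 | methiodide of F1 | O=C1O[C@@]2(CC[C@@]1(C)[C@H]2C=C)[C@@H](C)CC(=O)CC[N+](C)(C)C.[I-]
F3 | step 13 | vinyl ketone (C8(=O)–C7H=CH2) with the C5 vinyl group | O=C1O[C@@]2(CC[C@@]1(C)[C@H]2C=C)[C@@H](C)CC(=O)C=C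
F4 | step 13 | tricyclic cycloheptenone lactone (C6=C7–C8=O) | O=C1O[C@]23CC[C@@]1(C)[C@H]2C=CC(=O)C[C@@H]3C
F5 | step 17 | lactol of 27 | OC1O[C@]23CC[C@@]1(C)[C@H]2[C@H]1[C@@H](CC[C@@H]3C)C1(C)C
F6 | step 17 | C1,C7' diol with the 2,4,6-trifluorophenyl group on C7' | O[C@]12CC[C@](C)(C(O)c3c(F)cc(F)cc3F)[C@H]1[C@H]1[C@@H](CC[C@@H]2C)C1(C)C
F7 | step 17 | C1-hydroxy 2,4,6-trifluorophenyl ketone | O[C@]12CC[C@](C)(C(=O)c3c(F)cc(F)cc3F)[C@H]1[C@H]1[C@@H](CC[C@@H]2C)C1(C)C
F8 | step 11 | C6 aldehyde of the bridged lactone methyl ketone | O=C1O[C@@]2(CC[C@@]1(C)[C@H]2C=O)[C@@H](C)CC(C)=O
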